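**Plan**

1. Numbering: ring A is the pyranone (O1, C2–C6). Ring B is the benzene ring with C1' (CH2 bridge), C2' (OCH3), C3' (H), C4' (OH), C5' (acyl) and C6' (OH).
2. Cuts: (a) both bonds of the CH2 bridge (C3–CH2 and CH2–C1'); (b) after ethyl is traced back to vinyl, the bond between the C5' ketone carbon and its methine carbon; (c) C4–C5 and O1–C2 of ring A.
3. Enabling feature: the ketone carbon on C5' of ring B sits between the free hydroxyls on C4' and C6' and carries a CH(CH3)(C2H5) group. It can therefore be read as the formyl carbon of a symmetrical salicylaldehyde whose C–H has added across one C=C of buta-1,3-diene, the second C=C being reduced afterwards.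
4. Forward order: ring A is closed from the silyl enol ether of 3-pentanone and malonyl dichloride (the only ring made; ring B is bought). The aldehyde is hydroacylated with butadiene, the vinyl group is hydrogenated, and the two halves are joined last through the carbon of a methyleneiminium salt.
5. Stereochemistry: the single (R) centre is created in the hydroacylation under control of a chiral bisphosphine on rhodium. The later steps do not touch it and the descriptor stays (R).

Key step: step 3

Assumption: aldehyde 6 is taken as purchasable; the sense of induction of the SEGPHOS ligand cannot be predicted, so one calibration run settles the choice of enantiomer.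

**Route**

Step 1
Reactants: 1 3-pentanone
Product: 2 3-(trimethylsilyloxy)pent-2-ene (E/Z mixture)
Conditions: TMSOTf (1.05 equiv), Et3N (1.2 equiv), Et2O, 0 °C → rt; distillation
Reagents that add atoms: trimethylsilyl trifluoromethanesulfonate, C[Si](C)(C)OS(=O)(=O)C(F)(F)F
Why: Silyl enol ether formation by O-silylation/deprotonation of a symmetrical ketone, so there is no regiochemical choice, and the alkene geometry is irrelevant because it is lost in step 2.

Step 2
Reactants: 2 3-(trimethylsilyloxy)pent-2-ene; 3 malonyl dichloride
Product: 5 6-ethyl-4-hydroxy-5-methyl-2H-pyran-2-one, via 4-methyl-3,5-dioxoheptanoyl chloride 4 (not isolated)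
Conditions: 3 (1.0 equiv), Et2O, −78 °C → rt, overnight, no base; product collected by filtration and recrystallisation
Reagents that add atoms: none
Why: Effenberger pyranone synthesis: C-acylation of the silyl enol ether by one acyl chloride gives the diketo acid chloride, whose ethyl-ketone enol is O-acylated by the second acyl chloride to close the six-membered lactone (ring A).

Step 3
Reactants: 6 2,6-dihydroxy-4-methoxybenzaldehyde; 7 buta-1,3-diene
Product: 8 (2R)-1-(2,6-dihydroxy-4-methoxyphenyl)-2-methylbut-3-en-1-one
Conditions: [Rh(C8H12)(OCH3)]2 (2.5 mol %; C8H12 = 1,5-cyclooctadiene), DTBM-SEGPHOS (5.5 mol %, the one enantiomer that forms the (R)-ketone), 7 (5 equiv, solution in toluene), toluene, sealed vessel, 40 °C, no added acid or base; short silica plug, then straight into step 4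
Reagents that add atoms: none
Why: Proposed new method: the methoxide of the precatalyst turns one phenol of 6 into a phenoxide on monovalent rhodium, and oxidative addition of the chelated formyl C–H gives an acyl hydride of trivalent rhodium held in a five-membered acyl–phenoxide chelate that resists decarbonylation; butadiene inserts into Rh–H to give an η3-1-methylallyl acyl complex, and C–C reductive elimination at the methyl-bearing allyl terminus gives the branched β,γ-unsaturated ketone, so the formyl carbon ends up bonded to carbon as an acyl anion equivalent. The closest known reactions are the rhodium-catalysed, phenoxide-directed intermolecular hydroacylations of alkenes, norbornadienes and non-conjugated dienes by salicylaldehydes (enantioselective variants with chiral phosphorus ligands included) and the ruthenium hydride and cobalt hydroacylations of 1,3-dienes to β,γ-unsaturated ketones, whereas an enantioselective branched addition of a salicylaldehyde to butadiene itself is not established. No ring is formed. The new (R) centre is controlled by the chiral bisphosphine, which at the reductive elimination has to tell a methyl from a vinyl group on the allyl terminus, a far larger difference than the methyl/ethyl pair left in the target after hydrogenation. The step needs branched (1,2) rather than linear (1,4) coupling, one enantioface, and no migration of the new alkene into conjugation; the first two rest on the bulky ligand pocket and on the tendency of rhodium allyls to couple at the substituted terminus, the third on mild temperature and on a precatalyst that releases only methanol. The substrate helps because the aldehyde is symmetrical (either hydroxyl can chelate, so the acyl position is unambiguous) and its ortho-phenoxide anchors the acyl hydride so that C–H activation is fast at low temperature.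

Step 4
Reactants: 8 (2R)-1-(2,6-dihydroxy-4-methoxyphenyl)-2-methylbut-3-en-1-one
Product: 9 (2R)-1-(2,6-dihydroxy-4-methoxyphenyl)-2-methylbutan-1-one
Conditions: H2 (1 atm), RhCl(PPh3)3 (5 mol %), degassed toluene–EtOH 1:1, rt
Reagents that add atoms: none
Why: Homogeneous hydrogenation with Wilkinson's catalyst RhCl(PPh3)3 reduces a monosubstituted alkene quickly with little double-bond migration and leaves the aryl ketone and phenols alone; the stereocentre is not a reacting atom and stays (R) because ethyl still ranks above methyl.

Step 5
Reactants: 5 6-ethyl-4-hydroxy-5-methyl-2H-pyran-2-one; 9 (2R)-1-(2,6-dihydroxy-4-methoxyphenyl)-2-methylbutan-1-one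
Product: 12 3-({2,4-dihydroxy-6-methoxy-3-[(2R)-2-methylbutanoyl]phenyl}methyl)-6-ethyl-4-hydroxy-5-methyl-2H-pyran-2-one, via Mannich base 10 (not isolated), via methylidene pyrandione 11 (not isolated)
Conditions: 5, CH2=NMe2+ I− (1.0 equiv), CH2Cl2, rt, 1 h; then 9 (1.3 equiv, excess recovered), 40 °C
Reagents that add atoms: N,N-dimethylmethylideneammonium iodide (Eschenmoser's salt), C=[N+](C)C.[I-]
Why: Mannich aminomethylation of the pyranone C3, thermal loss of dimethylamine to the methylidene dione and Friedel–Crafts-type conjugate addition of a free ring carbon of the acylphloroglucinol, i.e. the methylene-bridging reaction established for phloroglucinol–pyranone dimers; the two free ring positions of 9 are equivalent and the side-chain centre is not involved.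

**Compound list**

1 | 3-pentanone | CCC(=O)CC | starting material
2 | 3-(trimethylsilyloxy)pent-2-ene (E/Z mixture) | CC=C(CC)O[Si](C)(C)C | intermediate
3 | malonyl dichloride | O=C(Cl)CC(=O)Cl | starting material
4 | 4-methyl-3,5-dioxoheptanoyl chloride (enolisable, not isolated) | CCC(=O)C(C)C(=O)CC(=O)Cl | intermediate
5 | 6-ethyl-4-hydroxy-5-methyl-2H-pyran-2-one | CCc1oc(=O)cc(O)c1C | intermediate
6 | 2,6-dihydroxy-4-methoxybenzaldehyde | COc1cc(O)c(C=O)c(O)c1 | starting material
7 | buta-1,3-diene | C=CC=C | starting material
8 | (2R)-1-(2,6-dihydroxy-4-methoxyphenyl)-2-methylbut-3-en-1-one | COc1cc(O)c(C(=O)[C@H](C)C=C)c(O)c1 | intermediate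
9 | (2R)-1-(2,6-dihydroxy-4-methoxyphenyl)-2-methylbutan-1-one | COc1cc(O)c(C(=O)[C@H](C)CC)c(O)c1 | intermediate
10 | 3-[(dimethylamino)methyl]-6-ethyl-4-hydroxy-5-methyl-2H-pyran-2-one (formed as its hydroiodide, not isolated) | CCc1oc(=O)c(CN(C)C)c(O)c1C | intermediate
11 | 6-ethyl-5-methyl-3-methylidene-2H-pyran-2,4(3H)-dione (not isolated) | CCC1=C(C)C(=O)C(=C)C(=O)O1 | intermediate
12 | 3-({2,4-dihydroxy-6-methoxy-3-[(2R)-2-methylbutanoyl]phenyl}methyl)-6-ethyl-4-hydroxy-5-methyl-2H-pyran-2-one | CCc1oc(=O)c(Cc2c(OC)cc(O)c(C(=O)[C@H](C)CC)c2O)c(O)c1C | target

**Step count**

Total: 5 steps. Longest linear sequence: 3 steps (6 → 8 → 9 → 12, or equally 1 → 2 → 5 → 12).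

**Steps most likely to fail**

Step 3 (proposed new method). Several things may go wrong:
- reductive elimination at the unsubstituted allyl terminus, giving the linear 1,4-adduct;
- weak facial discrimination by the ligand;
- decarbonylation of the acyl hydride, or rhodium-mediated oligomerisation of the diene;
- migration of the new alkene into conjugation, followed by oxa-Michael closure of a flanking phenol to a chromanone, which also erases the centre.

The fallback uses known chemistry, sets out from 6 and returns at 9, so that step 4 is bypassed as well. Both phenols of 6 are protected (NaH, MOMCl, DMF, 0 °C) to give 2,6-bis(methoxymethoxy)-4-methoxybenzaldehyde F1. Brown crotylboration follows, with the (E)-crotyldiisopinocampheylborane made from trans-but-2-ene, n-BuLi/KOt-Bu and (+)-Ipc2BOMe (the reagent derived from (−)-α-pinene), in THF at −78 °C with NaOH/H2O2 work-up. It should give the anti homoallylic alcohol (1R,2R)-1-[2,6-bis(methoxymethoxy)-4-methoxyphenyl]-2-methylbut-3-en-1-ol F2, in which the methyl-bearing carbon already has the required configuration. Hydrogenation (H2, RhCl(PPh3)3, toluene–EtOH) gives (1R,2R)-1-[2,6-bis(methoxymethoxy)-4-methoxyphenyl]-2-methylbutan-1-ol F3. Buffered Dess–Martin oxidation (NaHCO3, CH2Cl2) removes the carbinol centre and gives (2R)-1-[2,6-bis(methoxymethoxy)-4-methoxyphenyl]-2-methylbutan-1-one F4. Cleavage of both acetals (HCl, MeOH, 40 °C) returns 9.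

Step 5. What may go wrong is a second alkylation at the remaining free ring carbon (C3') of the product, or self-condensation of the pyranone with its own methylidene derivative to a methylene-bis(pyranone); both consume the electrophile. The fallback sets out from 9 and returns at 12. Rieche formylation (Cl2CHOCH3, TiCl4, CH2Cl2, −78 → 0 °C) places a single, deactivating formyl group on the ring and gives 2,4-dihydroxy-6-methoxy-3-[(2R)-2-methylbutanoyl]benzaldehyde F5. A three-component reductive Knoevenagel alkylation of 5 with this aldehyde and Hantzsch ester (L-proline cat., CH2Cl2, rt) then builds the same bridge with strict 1:1 stoichiometry and gives 12.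

Step 4. What may go wrong is metal-hydride-mediated migration of the terminal alkene into conjugation with the ketone before it is reduced, which would erase the centre, or slow turnover through chelation of the catalyst by the o-hydroxy ketone. The fallback sets out from 8 and returns at 9. It is a metal-free reduction with diimide generated from dipotassium azodicarboxylate (KO2C–N=N–CO2K) and acetic acid in MeOH at 0 °C → rt. This is a concerted syn transfer of H2 that cannot pass through metal alkyl or allyl intermediates. No new compound arises (entry F0).

**Further compounds**

F1 | step 3 | 2,6-bis(methoxymethoxy)-4-methoxybenzaldehyde | COCOc1cc(OC)cc(OCOC)c1C=O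
F2 | step 3 | (1R,2R)-1-[2,6-bis(methoxymethoxy)-4-methoxyphenyl]-2-methylbut-3-en-1-ol | COCOc1cc(OC)cc(OCOC)c1[C@H](O)[C@H](C)C=C
F3 | step 3 | (1R,2R)-1-[2,6-bis(methoxymethoxy)-4-methoxyphenyl]-2-methylbutan-1-ol | COCOc1cc(OC)cc(OCOC)c1[C@H](O)[C@H](C)CC
F4 | step 3 | (2R)-1-[2,6-bis(methoxymethoxy)-4-methoxyphenyl]-2-methylbutan-1-one | COCOc1cc(OC)cc(OCOC)c1C(=O)[C@H](C)CC
F5 | step 5 | 2,4-dihydroxy-6-methoxy-3-[(2R)-2-methylbutanoyl]benzaldehyde | COc1cc(O)c(C(=O)[C@H](C)CC)c(O)c1C=O
F0 | step 4 | none | none
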